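**Retrosynthetic overview**
- The target is reached by global O-debenzylation and ester-to-CH2OH reduction of a (2S,3R)-2-aryloxy-3-hydroxy ester (threo).
- Key disconnection: the alkyl C–O bond of the β-aryl ether, made by phenoxide displacement on a racemic 2-bromo-3-oxo ester. Both stereocentres are then set together in the same flask by asymmetric transfer hydrogenation with dynamic kinetic resolution.
- The phenol partner is 5,7-di-O-benzyltricin. Its pyranone ring (ring C, the only ring formed in the route) is closed before the coupling by Claisen–Schmidt condensation and iodine/DMSO oxidative cyclisation.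
- The bromo keto ester comes from 4'-benzyloxyacetophenone by Claisen condensation and bromination.

Assumption: the dibenzyl ether of 2',4',6'-trihydroxyacetophenone used for ring A is bought as a catalogue compound; all other starting materials are bulk chemicals.

**Step 1**
Reactants: 1 1-[4-(benzyloxy)phenyl]ethan-1-one
Product: 2 ethyl 3-[4-(benzyloxy)phenyl]-3-oxopropanoate
Conditions: NaH (2.5 equiv), (EtO)2CO (3 equiv), THF, reflux; then 1 M HCl
Reagents that add atoms: diethyl carbonate, CCOC(=O)OCC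
Why: Crossed Claisen condensation, in which the ketone enolate is acylated by diethyl carbonate and irreversible deprotonation of the β-keto ester drives the equilibrium; no stereocentre is formed.

**Step 2**
Reactants: 2 ethyl 3-[4-(benzyloxy)phenyl]-3-oxopropanoate
Product: 3 ethyl 3-[4-(benzyloxy)phenyl]-2-bromo-3-oxopropanoate (racemic)
Conditions: NBS (1.05 equiv), p-TsOH·H2O (10 mol%), CH2Cl2, 0 °C to rt
Reagents that add atoms: N-bromosuccinimide, O=C1CCC(=O)N1Br
Why: Electrophilic α-bromination of the enol of the 1,3-dicarbonyl, which is far more nucleophilic than the acyl-deactivated arene, so one equivalent gives the mono-bromide (racemic; this centre is re-set in step 5).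

**Step 3**
Reactants: 4 1-[2,4-bis(benzyloxy)-6-hydroxyphenyl]ethan-1-one; 5 4-hydroxy-3,5-dimethoxybenzaldehyde (syringaldehyde)
Product: 6 (E)-1-[2,4-bis(benzyloxy)-6-hydroxyphenyl]-3-(4-hydroxy-3,5-dimethoxyphenyl)prop-2-en-1-one
Conditions: KOH (50% aq., 10 equiv), EtOH, 50 °C; then 1 M HCl
Reagents that add atoms: none
Why: Claisen–Schmidt aldol condensation with E1cB dehydration to the conjugated (E)-chalcone, where excess concentrated KOH and warming compensate for the low electrophilicity of the phenoxide form of the aldehyde.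

**Step 4**
Reactants: 6 (E)-1-[2,4-bis(benzyloxy)-6-hydroxyphenyl]-3-(4-hydroxy-3,5-dimethoxyphenyl)prop-2-en-1-one
Product: 7 5,7-bis(benzyloxy)-2-(4-hydroxy-3,5-dimethoxyphenyl)-4H-chromen-4-one (5,7-di-O-benzyltricin)
Conditions: I2 (10 mol%), DMSO, 130 °C; then aq. Na2S2O3
Reagents that add atoms: none
Why: Iodine/DMSO oxidative cyclisation of a 2'-hydroxychalcone (intramolecular oxa-Michael addition, α-iodination and HI elimination, with DMSO re-oxidising HI) closes ring C and leaves the benzyl ethers and the hindered phenol untouched.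

**Step 5**
Reactants: 7 5,7-bis(benzyloxy)-2-(4-hydroxy-3,5-dimethoxyphenyl)-4H-chromen-4-one; 3 ethyl 3-[4-(benzyloxy)phenyl]-2-bromo-3-oxopropanoate
Product: 9 ethyl (2S,3R)-3-[4-(benzyloxy)phenyl]-2-{4-[5,7-bis(benzyloxy)-4-oxo-4H-chromen-2-yl]-2,6-dimethoxyphenoxy}-3-hydroxypropanoate, via racemic keto ester 8 (not isolated)
Conditions: K2CO3 (1.5 equiv), DMF, 0 °C to rt; then HCO2H/Et3N (5:2), RuCl[(S,S)-TsDPEN](p-cymene) (2 mol%), 35 °C (TsDPEN = N-tosyl-1,2-diphenylethylenediamine)
Reagents that add atoms: none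
Why: Proposed new method: the phenoxide of 7 displaces bromide from 3 (Williamson-type SN2 at an α-halo-β-keto ester, which forms the key C–O bond), and the resulting α-aryloxy-β-keto ester 8, whose C2–H is acidic enough to racemise rapidly in HCO2H/Et3N, is reduced in the same pot by Noyori–Ikariya asymmetric transfer hydrogenation with dynamic kinetic resolution, in which the (S,S)-catalyst delivers hydride to one ketone face (aryl held in the CH/π site of the η6-arene, giving 3R) and the polar Felkin–Anh preference for hydride attack anti to the electronegative aryloxy group selects the 2S epimer, so the syn (threo) 2S,3R product results; the closest known reaction is the syn-selective Ru/TsDPEN transfer hydrogenation with dynamic kinetic resolution of α-alkoxy-β-keto esters, which has not been shown for α-aryloxy substrates carrying a 2,6-disubstituted flavonoid phenoxy group nor run in one pot with the etherification.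

**Step 6**
Reactants: 9 ethyl (2S,3R)-3-[4-(benzyloxy)phenyl]-2-{4-[5,7-bis(benzyloxy)-4-oxo-4H-chromen-2-yl]-2,6-dimethoxyphenoxy}-3-hydroxypropanoate
Product: 10 5,7-bis(benzyloxy)-2-[4-({(1R,2R)-1-[4-(benzyloxy)phenyl]-1,3-dihydroxypropan-2-yl}oxy)-3,5-dimethoxyphenyl]-4H-chromen-4-one
Conditions: NaBH4 (4 equiv), THF/EtOH (1:1), 0 °C to rt; then aq. NH4Cl
Reagents that add atoms: none
Why: Borohydride reduction of an α-aryloxy-β-hydroxy ester, activated by its two neighbouring oxygen substituents, while the electron-rich 5,7-dialkoxyflavone carbonyl (a vinylogous ester) reacts much more slowly; no bond to either stereocentre is touched (the descriptor at the ether carbon changes from S to R only through the priority change from CO2Et to CH2OH).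

**Step 7**
Reactants: 10 5,7-bis(benzyloxy)-2-[4-({(1R,2R)-1-[4-(benzyloxy)phenyl]-1,3-dihydroxypropan-2-yl}oxy)-3,5-dimethoxyphenyl]-4H-chromen-4-one
Product: 11 5,7-dihydroxy-2-[4-({(1R,2R)-1,3-dihydroxy-1-(4-hydroxyphenyl)propan-2-yl}oxy)-3,5-dimethoxyphenyl]-4H-chromen-4-one
Conditions: H2 (1 atm), Pd/C (10 wt%), THF/MeOH, rt
Reagents that add atoms: none
Why: Catalytic hydrogenolysis of the three aryl benzyl ethers under neutral conditions, which leaves the flavone enone, the alkyl aryl ether and the secondary benzylic alcohol intact and does not affect the stereocentres.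

**Compound list**
1 | 1-[4-(benzyloxy)phenyl]ethan-1-one | CC(=O)c1ccc(OCc2ccccc2)cc1 | starting material
2 | ethyl 3-[4-(benzyloxy)phenyl]-3-oxopropanoate | CCOC(=O)CC(=O)c1ccc(OCc2ccccc2)cc1 | intermediate
3 | ethyl 3-[4-(benzyloxy)phenyl]-2-bromo-3-oxopropanoate (racemic) | CCOC(=O)C(Br)C(=O)c1ccc(OCc2ccccc2)cc1 | intermediate
4 | 1-[2,4-bis(benzyloxy)-6-hydroxyphenyl]ethan-1-one | CC(=O)c1c(O)cc(OCc2ccccc2)cc1OCc1ccccc1 | starting material
5 | 4-hydroxy-3,5-dimethoxybenzaldehyde (syringaldehyde) | COc1cc(C=O)cc(OC)c1O | starting material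
6 | (E)-1-[2,4-bis(benzyloxy)-6-hydroxyphenyl]-3-(4-hydroxy-3,5-dimethoxyphenyl)prop-2-en-1-one | COc1cc(/C=C/C(=O)c2c(O)cc(OCc3ccccc3)cc2OCc2ccccc2)cc(OC)c1O | intermediate
7 | 5,7-bis(benzyloxy)-2-(4-hydroxy-3,5-dimethoxyphenyl)-4H-chromen-4-one | COc1cc(-c2cc(=O)c3c(OCc4ccccc4)cc(OCc4ccccc4)cc3o2)cc(OC)c1O | intermediate
8 | ethyl 3-[4-(benzyloxy)phenyl]-2-{4-[5,7-bis(benzyloxy)-4-oxo-4H-chromen-2-yl]-2,6-dimethoxyphenoxy}-3-oxopropanoate (racemic, formed in the flask) | COc1cc(-c2cc(=O)c3c(OCc4ccccc4)cc(OCc4ccccc4)cc3o2)cc(OC)c1OC(C(=O)OCC)C(=O)c1ccc(OCc2ccccc2)cc1 | intermediate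
9 | ethyl (2S,3R)-3-[4-(benzyloxy)phenyl]-2-{4-[5,7-bis(benzyloxy)-4-oxo-4H-chromen-2-yl]-2,6-dimethoxyphenoxy}-3-hydroxypropanoate | COc1cc(-c2cc(=O)c3c(OCc4ccccc4)cc(OCc4ccccc4)cc3o2)cc(OC)c1O[C@H](C(=O)OCC)[C@H](O)c1ccc(OCc2ccccc2)cc1 | intermediate
10 | 5,7-bis(benzyloxy)-2-[4-({(1R,2R)-1-[4-(benzyloxy)phenyl]-1,3-dihydroxypropan-2-yl}oxy)-3,5-dimethoxyphenyl]-4H-chromen-4-one | COc1cc(-c2cc(=O)c3c(OCc4ccccc4)cc(OCc4ccccc4)cc3o2)cc(OC)c1O[C@H](CO)[C@H](O)c1ccc(OCc2ccccc2)cc1 | intermediate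
11 | 5,7-dihydroxy-2-[4-({(1R,2R)-1,3-dihydroxy-1-(4-hydroxyphenyl)propan-2-yl}oxy)-3,5-dimethoxyphenyl]-4H-chromen-4-one | COc1cc(-c2cc(=O)c3c(O)cc(O)cc3o2)cc(OC)c1O[C@H](CO)[C@H](O)c1ccc(O)cc1 | target

**Step count and risks**
Total steps: 7. Longest linear sequence: 5 steps (steps 3, 4, 5, 6, 7; the branch through steps 1, 2, 5, 6, 7 is equally long).

The three steps most likely to fail:

Step 3. The phenoxide form of syringaldehyde is a poor aldol acceptor, so the condensation may stall or give a low yield. The fallback sets out from 5 and comes back at 7, replacing steps 3 and 4. MOMCl and iPr2NEt in CH2Cl2 convert 5 into 3,5-dimethoxy-4-(methoxymethoxy)benzaldehyde F1. This non-phenolic aldehyde condenses with 4 (KOH, EtOH, rt) to give (E)-1-[2,4-bis(benzyloxy)-6-hydroxyphenyl]-3-[3,5-dimethoxy-4-(methoxymethoxy)phenyl]prop-2-en-1-one F2. I2/DMSO at 130 °C then gives 5,7-bis(benzyloxy)-2-[3,5-dimethoxy-4-(methoxymethoxy)phenyl]-4H-chromen-4-one F3, and aqueous HCl in THF at 50 °C removes the acetal to give 7.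

Step 5 (the proposed new step). The bulky flavonoid aryloxy group may lower the syn selectivity or slow the reduction, and the one-pot change of medium may hurt the catalyst; if only the latter occurs, 8 can be isolated first. The fallback uses known auxiliary chemistry, sets out from 7 and comes back at 10, replacing steps 5 and 6. Phenol 7 is alkylated with (S)-4-benzyl-3-(chloroacetyl)oxazolidin-2-one (K2CO3, NaI, DMF) to give (S)-4-benzyl-3-({4-[5,7-bis(benzyloxy)-4-oxo-4H-chromen-2-yl]-2,6-dimethoxyphenoxy}acetyl)oxazolidin-2-one F4. Enolisation with Bu2BOTf and iPr2NEt in CH2Cl2 at −78 °C and addition of 4-(benzyloxy)benzaldehyde gives the Evans syn aldol (S)-4-benzyl-3-[(2S,3R)-3-[4-(benzyloxy)phenyl]-2-{4-[5,7-bis(benzyloxy)-4-oxo-4H-chromen-2-yl]-2,6-dimethoxyphenoxy}-3-hydroxypropanoyl]oxazolidin-2-one F5. LiBH4 in THF/MeOH at 0 °C cleaves the auxiliary reductively and gives diol 10 directly.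

Step 6. Borohydride may attack the non-chelated 5-benzyloxyflavone carbonyl (conjugate or direct reduction) before the ester is consumed. The fallback sets out from 9 and comes back at 11, replacing steps 6 and 7 by inverting their order. Hydrogenolysis of 9 (H2, Pd/C, THF/MeOH) gives ethyl (2S,3R)-2-[4-(5,7-dihydroxy-4-oxo-4H-chromen-2-yl)-2,6-dimethoxyphenoxy]-3-hydroxy-3-(4-hydroxyphenyl)propanoate F6. In F6 the flavone carbonyl is protected by the 5-OH chelate and by phenoxide formation under the reduction conditions, so NaBH4 in THF/EtOH at 0 °C reduces only the ester and gives the target 11.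

**Further compounds**
F1 | step 3 | 3,5-dimethoxy-4-(methoxymethoxy)benzaldehyde | COCOc1c(OC)cc(C=O)cc1OC
F2 | step 3 | (E)-1-[2,4-bis(benzyloxy)-6-hydroxyphenyl]-3-[3,5-dimethoxy-4-(methoxymethoxy)phenyl]prop-2-en-1-one | COCOc1c(OC)cc(/C=C/C(=O)c2c(O)cc(OCc3ccccc3)cc2OCc2ccccc2)cc1OC
F3 | step 3 | 5,7-bis(benzyloxy)-2-[3,5-dimethoxy-4-(methoxymethoxy)phenyl]-4H-chromen-4-one | COCOc1c(OC)cc(-c2cc(=O)c3c(OCc4ccccc4)cc(OCc4ccccc4)cc3o2)cc1OC
F4 | step 5 | (S)-4-benzyl-3-({4-[5,7-bis(benzyloxy)-4-oxo-4H-chromen-2-yl]-2,6-dimethoxyphenoxy}acetyl)oxazolidin-2-one | COc1cc(-c2cc(=O)c3c(OCc4ccccc4)cc(OCc4ccccc4)cc3o2)cc(OC)c1OCC(=O)N1[C@@H](Cc2ccccc2)COC1=O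
F5 | step 5 | (S)-4-benzyl-3-[(2S,3R)-3-[4-(benzyloxy)phenyl]-2-{4-[5,7-bis(benzyloxy)-4-oxo-4H-chromen-2-yl]-2,6-dimethoxyphenoxy}-3-hydroxypropanoyl]oxazolidin-2-one | COc1cc(-c2cc(=O)c3c(OCc4ccccc4)cc(OCc4ccccc4)cc3o2)cc(OC)c1O[C@H](C(=O)N1[C@@H](Cc2ccccc2)COC1=O)[C@H](O)c1ccc(OCc2ccccc2)cc1
F6 | step 6 | ethyl (2S,3R)-2-[4-(5,7-dihydroxy-4-oxo-4H-chromen-2-yl)-2,6-dimethoxyphenoxy]-3-hydroxy-3-(4-hydroxyphenyl)propanoate | COc1cc(-c2cc(=O)c3c(O)cc(O)cc3o2)cc(OC)c1O[C@H](C(=O)OCC)[C@H](O)c1ccc(O)cc1
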